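Late in the run, at 25 h, you want one ratio, monomer in chains over chains, in teal and in red, two flasks that differ in their initiator.

    initiator → 2 initiating radical (k1 = 0.0116 h⁻¹)
    free monomer + initiating radical → growing radical + monomer in chains (k2 = 2.87 × 10⁵ M⁻¹ s⁻¹)
    free monomer + growing radical → monomer in chains + growing radical, rate k3*[growing radical]*[free monomer] (k3 = 15600 M⁻¹ s⁻¹)
    2 growing radical → dead chain (k4 = 1.0 × 10⁷ M⁻¹ s⁻¹)

all flasks: free monomer 10 mM (fed, over 25 h); time 25 h
- teal: initiator 40 µM; the fed solution adds 0.10 times the starting volume
- red: initiator 120 µM; the fed solution adds 0.10 times the starting volume

- a step written with two of one species runs at k times the square of its concentration and takes two of it each time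
- every charge counts on the volume at the start, and the solution that is fed holds the whole dose
- the average divides the monomer in chains by the number of chains, living and dead together; two radicals that join make one chain
- run time (teal): 25 h

* which of the two ends with the longer chains by the average number of monomer units in a chain (living and dead chains, two that joined counted as one) ("neither" if they lie within 10%) (teal / red / neither)
* average number of monomer units in a chain (living and dead chains, two that joined counted as one) at the end, teal
* average number of monomer units in a chain (living and dead chains, two that joined counted as one) at the end, red

Amounts count per starting volume. Start with teal.

1. Chains. One initiator gives two radicals and two radicals make one chain, so in teal the chains equal the initiator decomposed, 10.1 µM.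
2. Radicals. Making balances joining at the square root of the initiator's decay constant times c(initiator) over the joining constant, with c(initiator) thinned by the feed. In teal at the end that is 2.96 nM. Its half-life by joining is 16.9 s, against a dosing time of 25 h, so the balance holds. Living chains are 0.0293% of the count, so they drop out.
3. Uptake. Free monomer now reacts in a pseudo-first-order way. Its uptake constant is the addition constant times c(growing radical), 0.166 h⁻¹ in teal.
4. Backlog. The feed brings 0.400 mM h⁻¹. The start fades on a time of about 6.02 h, against a dosing time of 25 h, so free monomer in teal sits near feed over uptake, 2.41 mM.
5. The weak link. Step 4 treats the uptake constant as fixed, but it sinks. Its relative rate of fall is half the initiator's decay constant plus half the dilution rate, 0.00762 h⁻¹. Free monomer trails its rising target by 4.59%, which leaves 2.30 mM in teal.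
6. Length. Charge minus backlog, over chains, gives 765 for teal. In red the uptake constant is 0.288 h⁻¹, the backlog 1.35 mM and the chains 30.2 µM, which gives 286. The longer chains: teal.

The forecast gives teal, with 765 for teal and 286 for red, holding that “Chains equal the initiator decomposed, since two radicals make one chain”.

The simulation gives 767 for teal and 286 for red. Free monomer in teal stands at 22.8% of the charge after 25.0 h, against 23.0% reckoned. In teal, a relative error in the uptake constant reaches the length multiplied by 0.298.

Take a neighbour like teal with 0.024 mM of initiator. Its uptake constant is 0.129 h⁻¹, its backlog 2.92 mM and its chains 6.04 µM, so the length comes to 1170. The simulation gives 1180, with 29% of the free monomer left.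

(The constants used here are made up; the run is a simulation.)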